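# Proposed synthesis of CNP0584120.1 by tethered oxidative α′-lactonisation

Atom labels follow the isochromene numbering of the target (C1, O2, C3, C4, C4a, C5–C8, C8a); the lactone atoms are primed (O1′, C2′–C6′). Ring A is the carbocycle, ring B the pyran.

## Analysis of the target

The target is an azaphilone, a 7,8-dihydro-6H-isochromen-6-one. Ring A (C4a, C5, C6, C7, C8, C8a) is a 5-chloro enone, and ring B (C1, O2, C3, C4) is a 2H-pyran that carries a (1E,3E,5S)-3,5-dimethylhepta-1,3-dienyl chain at C3. It has five stereocentres: the side-chain carbon, the tertiary carbinol C7 (S), its neighbour C8 (S), and C3′ (R) and C6′ (S) of the 6-methyloxane-2,4-dione bound to C8. The C7 hydroxyl and the C8–C3′ bond are cis. C6′ and the side-chain centre are remote and have to be brought in as such. C3′ lies between two carbonyl groups and is labile.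

The sensitive parts are:
- the vinylogous pyranone, which is electrophilic at C1 and C3;
- the α-ketol at C6/C7;
- the acidic β-keto lactone;
- the C8 hydrogen, whose loss together with the C7 oxygen would aromatise ring A;
- the conjugated triene.

The difficulty is the tetrasubstituted, oxygen-bearing C7 next to C8, with its oxygen on the same face as the bulky C8 substituent. That is the face an external oxidant avoids. The strategy rests on the carboxyl carbon C2′ of the C8 arm. It lies three bonds from C7, so a carboxylate oxygen can reach C7 through a five-membered ring. That ring can later hand its acyl group over to the C6′ oxygen and set the C7 hydroxyl free.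

## Retrosynthetic reasoning

**C3′–C4′ and the lactone oxygen.** The δ-lactone of 31 is cut at C3′–C4′ and, formally, at C2′–O1′, with C2′ re-attached to the C7 oxygen. This leads to the angular γ-lactone 28 and the β-lactone 29. The forward reaction is a Claisen acylation of the lactone enolate by 29 followed by acyl migration from O–C7 to O–C6′. The cut is made here because 29 brings C6′ with its configuration, and the γ-lactone protects the C7 oxygen until the last step. It is made last because only in 28 is C3′ the sole α-carbonyl C–H position.

**Ring B.** In 28 the O2–C3 bond and the C8a–C1 bond are cut. O2–C3 is the addition of an enol oxygen across an alkyne. C8a–C1 is a one-carbon electrophile at the γ-position of an enone. This gives the acetal 26 and then the ynenone 24. Ring B is made late because it is the most electrophilic part of the molecule.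

**C4a–C4.** The sp2–sp bond of 24 is cut to the enol triflate 16 and the terminal enyne 23. This is the most convergent point: the whole side chain with its stereocentre arrives in one cross-coupling.

**Side chain.** 23 is cut at its two alkenes, to the enal 20 and the phosphonate 21, and 20 to the chiral alcohol 17 and the ylide 18. Both olefinations are E-selective, and the only stereocentre comes from the chiral pool.

**Ring A functional groups.** 16 goes back to the chlorodione 15 and this to the methyl enol ether 13 (C5–Cl, C4a–O activation). The C4a oxygen thus serves first as the group that steers enolisation to C7 and then as the leaving group for the alkyne.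

**C7–O (key disconnection).** The C7–O bond of 13 is cut to give the keto acid 11. The forward reaction has to oxidise C7 and deliver the oxygen from the C8 arm. This is chosen over an external hydroxylation because the ring that forms can only be cis-fused, so the C7/C8 relation follows from geometry.

**Adjustments to 11.** 11 comes from the alcohol 10 by oxidation. 10 comes from the β-keto ester 8 by removal of two benzyl groups and decarboxylation. The extra ester on C7 in 8 is there on purpose: it makes C7 quaternary while the enol ether is formed.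

**Enol ether and C5–C6.** 8 is the enol ether of the dione 7. With C7 quaternary, etherification goes to the C4a oxygen. 7 is cut at C5–C6 (intramolecular Claisen condensation) to the keto diester 6. The C7 methyl group is in place before ring closure; a 5-substituted cyclohexane-1,3-dione without it would be achiral.

**C7–C8.** 6 is the methylation product of 5. 5 is cut at C7–C8 into the enone 3 and the malonate 4, a catalytic asymmetric Michael addition that sets C8. 3 comes from the aldehyde 1 and the ylide 2.

## Alternatives that were turned down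

**Alternative 1: gold carbocyclisation (C4a–C8a).**
- Disconnection and key step: ring A is cut at C4a–C8a. An open-chain diynone carrying an aldehyde-derived silyl enol ether (A1) would be closed by a cationic phosphine–gold catalyst in a 6-endo-dig attack of C8a on C4a. The product is the 3-alkynyl-4-formylcyclohexenone A2.
- For it: the side chain, the alkyne and the C1 formyl carbon are all in place when ring A forms. Triflation, cross-coupling and C8a formylation of the chosen route are not needed. On convergence and on the late stage this route is stronger.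
- Against it: C7 and C8 must already be present in A1. The hardest element, a tertiary silyloxy ketone centre with a defined relation to C8, has to be set by acyclic stereocontrol and gains nothing from the key step. The diynone offers two alkynes and two modes of attack (5-exo against 6-endo). The triene is exposed to the gold catalyst. C5 still has to be chlorinated on a sensitive dienynone. The arm is at the alcohol level and must still be oxidised and lactonised against a hindered tertiary silyl ether.
- Comparison: the chosen route spends three more steps at the end. In return the C7/C8 relation is fixed by a ring, not by an acyclic addition.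

**Alternative 2: carbene-catalysed crossed benzoin (C6–C7).**
- Disconnection and key step: ring A is cut at C6–C7. The keto aldehyde A3 would be closed by a chiral triazolium-derived carbene, whose acyl anion equivalent at C6 adds to the C7 methyl ketone and gives the α-ketol A4.
- For it: the tertiary carbinol is made in a C–C bond-forming step under catalyst control, and this type of closure to six-membered α-ketols is well known. The lactone is carried from the start as its methyl enol ether, so no late enolate acylation is needed. On that point it is stronger than the chosen route.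
- Against it: C8 in A3 is α to the reacting ketone and is activated by the enol-ether lactone, so it can epimerise under the basic carbene conditions. The cis relation then depends on a catalyst–substrate match that cannot be predicted, with the bulky C8 group next to the reacting carbonyl. In A4 ring A is saturated (ketal at C4a, methylene groups at C5 and C8a). The chloro enone, the alkynyl group and the C8a=C1 bond must all still be built, now beside a free tertiary α-ketol and an acid-labile enol ether.
- Comparison: the chosen route offers a relation that does not depend on matching. It also has a ring A that already carries oxygen at both C4a and C6.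

Key step: step 8

## Route

Assumption: C3′ lies between two carbonyl groups and equilibrates through the enol, so the last step is taken to deliver the thermodynamically preferred C3′ epimer, assumed to be the (3′R) form drawn in the target.

Step 1
Reactants: 1 3-(benzyloxy)propanal; 2 1-(triphenyl-λ5-phosphanylidene)propan-2-one
Product: 3 (3E)-6-(benzyloxy)hex-3-en-2-one
Conditions: CH2Cl2, 23 °C
Reagents that add atoms: none
Why: Wittig olefination with a ketone-stabilised ylide is E-selective and neutral, so the β-benzyloxy aldehyde is not eliminated.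

Step 2
Reactants: 3 (3E)-6-(benzyloxy)hex-3-en-2-one; 4 dibenzyl propanedioate
Product: 5 dibenzyl 2-[(3S)-1-(benzyloxy)-5-oxohexan-3-yl]propanedioate
Conditions: 9-amino-9-deoxy-epi-quinidine (20 mol %), PhCO2H (40 mol %), THF, 23 °C
Reagents that add atoms: none
Why: Asymmetric Michael addition under primary-amine iminium catalysis: the enone condenses with the cinchona amine and the malonate adds to the β-carbon of the iminium ion; addition to the Si face of C4 of 3 is required for the (3S) centre (the future C8), and the quinine-derived pseudoenantiomer of the catalyst is used instead if the sense of induction should be the opposite one.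

Step 3
Reactants: 5 dibenzyl 2-[(3S)-1-(benzyloxy)-5-oxohexan-3-yl]propanedioate
Product: 6 dibenzyl 2-[(3S)-1-(benzyloxy)-5-oxohexan-3-yl]-2-methylpropanedioate
Conditions: NaH, MeI, THF, 0 → 23 °C
Reagents that add atoms: iodomethane, CI
Why: Malonate C-alkylation at by far the most acidic C–H of the molecule; the methyl group is the future C7 methyl and makes C7 quaternary, which keeps ring A unsymmetrical after cyclisation and later directs the enol ether to the C4a oxygen.

Step 4
Reactants: 6 dibenzyl 2-[(3S)-1-(benzyloxy)-5-oxohexan-3-yl]-2-methylpropanedioate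
Product: 7 benzyl (6S)-6-[2-(benzyloxy)ethyl]-1-methyl-2,4-dioxocyclohexane-1-carboxylate (both C1 epimers)
Conditions: LiN(SiMe3)2 (2.5 equiv), THF, −78 → 0 °C; 1 M HCl
Reagents that add atoms: none
Why: Dieckmann-type intramolecular Claisen condensation: kinetic deprotonation of the methyl ketone at CH3 (C5), six-membered attack on one benzyl ester, and trapping of the acidic 1,3-dione as its enolate by the excess base, which protects it from retro-Claisen cleavage; C8 is not touched, and the two C7 epimers (either ester may react) converge in step 6.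

Step 5
Reactants: 7 benzyl (6S)-6-[2-(benzyloxy)ethyl]-1-methyl-2,4-dioxocyclohexane-1-carboxylate
Product: 8 benzyl (6S)-6-[2-(benzyloxy)ethyl]-4-methoxy-1-methyl-2-oxocyclohex-3-ene-1-carboxylate (both C1 epimers)
Conditions: HC(OMe)3, TsOH·H2O (cat.), MeOH, 23 °C
Reagents that add atoms: trimethyl orthoformate, COC(OC)OC
Why: Acid-catalysed enol etherification of a cyclic 1,3-dione; the C6 carbonyl is flanked by the quaternary C7, so the methoxy group goes to C4a and the ketone stays at C6, as with 4,4-disubstituted cyclohexane-1,3-diones.

Step 6
Reactants: 8 benzyl (6S)-6-[2-(benzyloxy)ethyl]-4-methoxy-1-methyl-2-oxocyclohex-3-ene-1-carboxylate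
Product: 10 (5S,6R)-5-(2-hydroxyethyl)-3-methoxy-6-methylcyclohex-2-en-1-one, via β-keto acid 9 (not isolated)
Conditions: H2 (1 atm), Pd(OH)2/C, EtOAc–EtOH, 23 °C; then 60 °C; then K2CO3, MeOH, 23 °C
Reagents that add atoms: none
Why: Hydrogenolysis cleaves the benzyl ester and the benzyl ether, the β-keto acid 9 decarboxylates through its enol on warming, and K2CO3/MeOH equilibrates C7 (α to the ketone) to the trans isomer; either C7 epimer would give the same enolate in step 8.

Step 7
Reactants: 10 (5S,6R)-5-(2-hydroxyethyl)-3-methoxy-6-methylcyclohex-2-en-1-one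
Product: 11 2-[(1R,2R)-5-methoxy-2-methyl-3-oxocyclohex-4-en-1-yl]acetic acid
Conditions: TEMPO (cat.), PhI(OAc)2, MeCN–H2O, 23 °C
Reagents that add atoms: water, O
Why: Oxoammonium-catalysed (TEMPO) oxidation of the primary alcohol through the aldehyde hydrate to the acid under near-neutral conditions, which leave the vinylogous ester intact.

Step 8
Reactants: 11 2-[(1R,2R)-5-methoxy-2-methyl-3-oxocyclohex-4-en-1-yl]acetic acid
Product: 13 (3aR,7aS)-5-methoxy-7a-methyl-3a,4-dihydro-1-benzofuran-2,7(3H,7aH)-dione, via α′-iodo acid 12 (not isolated)
Conditions: LiN(iPr)2 (2.2 equiv), THF, −78 °C; I2 (1.1 equiv), −78 → 23 °C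
Reagents that add atoms: none
Why: Proposed new method: two equivalents of LiN(iPr)2 give the lithium carboxylate and, by kinetic deprotonation of the 3-methoxy enone at its only α′ hydrogen, the cross-conjugated C6–C7 enolate, which iodine converts into the tertiary α′-iodo ketone 12 with iodine on the face away from the C8 arm (an acyl hypoiodite formed at the carboxylate may transfer iodine to the same carbon). The carboxylate then displaces iodide from the opposite face with inversion and forms the C7–O bond and the γ-lactone. The closest known reaction types are the iodine oxidation of keto-acid dianions and the iodine- or PhI(OAc)2-mediated α-acyloxylation (oxylactonisation) of ketones by carboxylic acids, neither shown at a tertiary α′-carbon of a vinylogous ester. The ring closed is the five-membered lactone, in the 5-exo-tet mode (the C7–I bond is exocyclic to the forming ring). The new stereocentre C7 is controlled by the tether: the arm on C8 reaches C7 only on its own face, so the bicycle is cis-fused and the oxygen is cis to the C8–C3′ bond, and an iodide on the wrong face can epimerise by exchange with the LiI present before it closes. The step needs α′ (C7) and not γ (C8a) enolisation, which kinetic amide-base deprotonation of a 3-alkoxy enone provides because C5 is sp2 and the γ-hydrogens are removed more slowly. It also needs substitution to outrun loss of HI towards C8, which is favoured because the nucleophile is intramolecular and already ionised.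

Step 9
Reactants: 13 (3aR,7aS)-5-methoxy-7a-methyl-3a,4-dihydro-1-benzofuran-2,7(3H,7aH)-dione
Product: 15 (3aR,7aS)-6-chloro-5-hydroxy-7a-methyl-3a,4-dihydro-1-benzofuran-2,7(3H,7aH)-dione (enol form of the 2-chloro-1,3-dione), via 6-chloro enol ether 14 (not isolated)
Conditions: N-chlorosuccinimide, MeCN, 23 °C; then 2 M HCl, THF, 40 °C
Reagents that add atoms: N-chlorosuccinimide, O=C1CCC(=O)N1Cl; water, O
Why: Electrophilic chlorination of the vinylogous ester at its nucleophilic α-carbon C5, then acid hydrolysis of the enol ether to the 2-chloro-1,3-dione; C7 is quaternary and the γ-lactone is stable to dilute acid.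

Step 10
Reactants: 15 (3aR,7aS)-6-chloro-5-hydroxy-7a-methyl-3a,4-dihydro-1-benzofuran-2,7(3H,7aH)-dione
Product: 16 (3aR,7aS)-6-chloro-7a-methyl-2,7-dioxo-2,3,3a,4,7,7a-hexahydro-1-benzofuran-5-yl trifluoromethanesulfonate
Conditions: Tf2O, Et3N, CH2Cl2, −78 °C
Reagents that add atoms: trifluoromethanesulfonic anhydride, O=S(=O)(OS(=O)(=O)C(F)(F)F)C(F)(F)F
Why: Enol triflate formation by O-sulfonylation of the dione enolate; the oxygen on C4a reacts because the oxygen on C6 is shielded by the quaternary C7 and made less nucleophilic by the neighbouring acyloxy group, so the C4a vinylogous acyl triflate results.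

Step 11
Reactants: 17 (2S)-2-methylbutan-1-ol; 18 2-(triphenyl-λ5-phosphanylidene)propanal
Product: 20 (2E,4S)-2,4-dimethylhex-2-enal, via (2S)-2-methylbutanal 19 (not isolated)
Conditions: TEMPO (cat.), PhI(OAc)2, CH2Cl2, 23 °C; then 18, 40 °C
Reagents that add atoms: none
Why: TEMPO/PhI(OAc)2 oxidation gives the configurationally fragile aldehyde 19, which is trapped in the same flask by E-selective Wittig olefination with the formyl-stabilised ylide, so the α-stereocentre is never isolated or exposed to strong base.

Step 12
Reactants: 20 (2E,4S)-2,4-dimethylhex-2-enal; 21 diethyl [3-(trimethylsilyl)prop-2-yn-1-yl]phosphonate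
Product: 23 (3E,5E,7S)-5,7-dimethylnona-3,5-dien-1-yne, via silylated enyne 22 (not isolated)
Conditions: LiN(SiMe3)2, THF, −78 → 0 °C; then K2CO3, MeOH, 23 °C
Reagents that add atoms: none
Why: Horner–Wadsworth–Emmons olefination with the propargylic phosphonate anion gives the (E)-enyne, and K2CO3/MeOH removes the alkynyl silyl group.

Step 13
Reactants: 16 (3aR,7aS)-6-chloro-7a-methyl-2,7-dioxo-2,3,3a,4,7,7a-hexahydro-1-benzofuran-5-yl trifluoromethanesulfonate; 23 (3E,5E,7S)-5,7-dimethylnona-3,5-dien-1-yne
Product: 24 (3aR,7aS)-6-chloro-5-[(3E,5E,7S)-5,7-dimethylnona-3,5-dien-1-yn-1-yl]-7a-methyl-3a,4-dihydro-1-benzofuran-2,7(3H,7aH)-dione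
Conditions: Pd(PPh3)2Cl2 (5 mol %), CuI (10 mol %), iPr2NEt, THF, 23 °C
Reagents that add atoms: none
Why: Sonogashira coupling; oxidative addition of zerovalent palladium into the electron-poor C4a–OTf bond is fast at room temperature and the C5–Cl bond is left alone, and the tertiary amine cannot add to the triflate or the ynenone.

Step 14
Reactants: 24 (3aR,7aS)-6-chloro-5-[(3E,5E,7S)-5,7-dimethylnona-3,5-dien-1-yn-1-yl]-7a-methyl-3a,4-dihydro-1-benzofuran-2,7(3H,7aH)-dione
Product: 26 (3aS,4S,7aS)-6-chloro-4-(dimethoxymethyl)-5-[(3E,5E,7S)-5,7-dimethylnona-3,5-dien-1-yn-1-yl]-7a-methyl-3a,4-dihydro-1-benzofuran-2,7(3H,7aH)-dione, via trimethylsilyl dienol ether 25 (not isolated)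
Conditions: Me3SiOTf, iPr2NEt, CH2Cl2, 0 °C; then HC(OMe)3, −78 → −20 °C
Reagents that add atoms: trimethyl orthoformate, COC(OC)OC
Why: Soft enolisation of the enone (C7 has no hydrogen, so only the γ-hydrogen at C8a can be removed) gives the 2-silyloxy diene 25, which reacts with the dimethoxycarbenium ion from the orthoformate at its γ-terminus C8a and not at the fully substituted C5 (vinylogous Mukaiyama reaction); attack anti to the C8 arm is expected, and the new centre is lost in step 15.

Step 15
Reactants: 26 (3aS,4S,7aS)-6-chloro-4-(dimethoxymethyl)-5-[(3E,5E,7S)-5,7-dimethylnona-3,5-dien-1-yn-1-yl]-7a-methyl-3a,4-dihydro-1-benzofuran-2,7(3H,7aH)-dione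
Product: 28 (7S,8S)-5-chloro-3-[(1E,3E,5S)-3,5-dimethylhepta-1,3-dien-1-yl]-7-methyl-7,8-dihydro-6H-isochromen-6-one bearing the cis-fused γ-lactone O(C7)–C(=O)–CH2–(C8), via hydroxymethylene dienone 27 (not isolated)
Conditions: CF3CO2H, H2O, CH2Cl2, 0 °C; then Ph3PAuNTf2 (5 mol %), CH2Cl2, 23 °C
Reagents that add atoms: water, O
Why: Acetal hydrolysis gives the C8a aldehyde, which enolises into conjugation (27); the gold π-acid activates the alkyne and the enol oxygen adds to C3 in a 6-endo-dig oxa-cyclisation, the electronically matched mode because C3 is also the terminus of the ynenone, and protodeauration leaves ring B with the C8a=C1 and C3=C4 double bonds.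

Step 16
Reactants: 28 (7S,8S)-5-chloro-3-[(1E,3E,5S)-3,5-dimethylhepta-1,3-dien-1-yl]-7-methyl-7,8-dihydro-6H-isochromen-6-one bearing the cis-fused γ-lactone; 29 (4S)-4-methyloxetan-2-one
Product: 31 (7S,8S)-5-chloro-3-[(1E,3E,5S)-3,5-dimethylhepta-1,3-dien-1-yl]-7-hydroxy-7-methyl-8-[(3R,6S)-6-methyl-2,4-dioxooxan-3-yl]-7,8-dihydro-6H-isochromen-6-one, via 3′-acyl γ-lactone 30 (not isolated)
Conditions: LiN(SiMe3)2 (1.1 equiv), THF, −78 °C; 29, −78 → 23 °C; AcOH
Reagents that add atoms: none
Why: Crossed Claisen acylation: C3′ is the only α-carbonyl C–H left in 28, and its lithium enolate attacks the acyl carbon of the β-lactone (acyl–oxygen cleavage, so C6′ keeps its S configuration) to give 30; the freed C6′ alkoxide then attacks C2′ and the lactone moves from the C7 oxygen to the C6′ oxygen (translactonisation), driven by the strongly stabilised enolate of the cyclic β-keto δ-lactone, which sets the C7 hydroxyl free while C3′ settles by enolisation.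

## Compound list

1 | 3-(benzyloxy)propanal | O=CCCOCc1ccccc1 | starting material
2 | 1-(triphenyl-λ5-phosphanylidene)propan-2-one | CC(=O)C=P(c1ccccc1)(c1ccccc1)c1ccccc1 | starting material
3 | (3E)-6-(benzyloxy)hex-3-en-2-one | CC(=O)/C=C/CCOCc1ccccc1 | intermediate
4 | dibenzyl propanedioate | O=C(CC(=O)OCc1ccccc1)OCc1ccccc1 | starting material
5 | dibenzyl 2-[(3S)-1-(benzyloxy)-5-oxohexan-3-yl]propanedioate | O=C(OCc1ccccc1)C(C(=O)OCc1ccccc1)[C@@H](CCOCc1ccccc1)CC(C)=O | intermediate
6 | dibenzyl 2-[(3S)-1-(benzyloxy)-5-oxohexan-3-yl]-2-methylpropanedioate | O=C(OCc1ccccc1)C(C)(C(=O)OCc1ccccc1)[C@@H](CCOCc1ccccc1)CC(C)=O | intermediate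
7 | benzyl (6S)-6-[2-(benzyloxy)ethyl]-1-methyl-2,4-dioxocyclohexane-1-carboxylate (C1 epimers, centre removed in step 6) | O=C1CC(=O)C(C)(C(=O)OCc2ccccc2)[C@@H](CCOCc2ccccc2)C1 | intermediate
8 | benzyl (6S)-6-[2-(benzyloxy)ethyl]-4-methoxy-1-methyl-2-oxocyclohex-3-ene-1-carboxylate (C1 epimers) | COC1=CC(=O)C(C)(C(=O)OCc2ccccc2)[C@@H](CCOCc2ccccc2)C1 | intermediate
9 | (6S)-6-(2-hydroxyethyl)-4-methoxy-1-methyl-2-oxocyclohex-3-ene-1-carboxylic acid (C1 epimers) | COC1=CC(=O)C(C)(C(=O)O)[C@@H](CCO)C1 | intermediate (not isolated)
10 | (5S,6R)-5-(2-hydroxyethyl)-3-methoxy-6-methylcyclohex-2-en-1-one (trans) | COC1=CC(=O)[C@H](C)[C@@H](CCO)C1 | intermediate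
11 | 2-[(1R,2R)-5-methoxy-2-methyl-3-oxocyclohex-4-en-1-yl]acetic acid (trans) | COC1=CC(=O)[C@H](C)[C@@H](CC(=O)O)C1 | intermediate
12 | 2-[(1R,2R)-2-iodo-5-methoxy-2-methyl-3-oxocyclohex-4-en-1-yl]acetic acid (iodine trans to the arm; lithium carboxylate in the flask) | COC1=CC(=O)[C@](C)(I)[C@@H](CC(=O)O)C1 | intermediate (not isolated)
13 | (3aR,7aS)-5-methoxy-7a-methyl-3a,4-dihydro-1-benzofuran-2,7(3H,7aH)-dione (cis-fused) | COC1=CC(=O)[C@@]2(C)OC(=O)C[C@H]2C1 | intermediate
14 | (3aR,7aS)-6-chloro-5-methoxy-7a-methyl-3a,4-dihydro-1-benzofuran-2,7(3H,7aH)-dione | COC1=C(Cl)C(=O)[C@@]2(C)OC(=O)C[C@H]2C1 | intermediate (not isolated)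
15 | (3aR,7aS)-6-chloro-5-hydroxy-7a-methyl-3a,4-dihydro-1-benzofuran-2,7(3H,7aH)-dione (enol form of the 2-chloro-1,3-dione) | OC1=C(Cl)C(=O)[C@@]2(C)OC(=O)C[C@H]2C1 | intermediate
16 | (3aR,7aS)-6-chloro-7a-methyl-2,7-dioxo-2,3,3a,4,7,7a-hexahydro-1-benzofuran-5-yl trifluoromethanesulfonate | O=S(=O)(OC1=C(Cl)C(=O)[C@@]2(C)OC(=O)C[C@H]2C1)C(F)(F)F | intermediate
17 | (2S)-2-methylbutan-1-ol | CC[C@H](C)CO | starting material
18 | 2-(triphenyl-λ5-phosphanylidene)propanal | CC(C=O)=P(c1ccccc1)(c1ccccc1)c1ccccc1 | starting material
19 | (2S)-2-methylbutanal | CC[C@H](C)C=O | intermediate (not isolated)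
20 | (2E,4S)-2,4-dimethylhex-2-enal | CC[C@H](C)/C=C(C)/C=O | intermediate
21 | diethyl [3-(trimethylsilyl)prop-2-yn-1-yl]phosphonate | CCOP(=O)(CC#C[Si](C)(C)C)OCC | starting material
22 | trimethyl[(3E,5E,7S)-5,7-dimethylnona-3,5-dien-1-yn-1-yl]silane | CC[C@H](C)/C=C(C)/C=C/C#C[Si](C)(C)C | intermediate (not isolated)
23 | (3E,5E,7S)-5,7-dimethylnona-3,5-dien-1-yne | CC[C@H](C)/C=C(C)/C=C/C#C | intermediate
24 | (3aR,7aS)-6-chloro-5-[(3E,5E,7S)-5,7-dimethylnona-3,5-dien-1-yn-1-yl]-7a-methyl-3a,4-dihydro-1-benzofuran-2,7(3H,7aH)-dione | CC[C@H](C)/C=C(C)/C=C/C#CC1=C(Cl)C(=O)[C@@]2(C)OC(=O)C[C@H]2C1 | intermediate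
25 | (3aS,7aS)-6-chloro-5-[(3E,5E,7S)-5,7-dimethylnona-3,5-dien-1-yn-1-yl]-7a-methyl-7-[(trimethylsilyl)oxy]-3a,7a-dihydro-1-benzofuran-2(3H)-one (silyl dienol ether of 24) | CC[C@H](C)/C=C(C)/C=C/C#CC1=C[C@@H]2CC(=O)O[C@]2(C)C(O[Si](C)(C)C)=C1Cl | intermediate (not isolated)
26 | (3aS,4S,7aS)-6-chloro-4-(dimethoxymethyl)-5-[(3E,5E,7S)-5,7-dimethylnona-3,5-dien-1-yn-1-yl]-7a-methyl-3a,4-dihydro-1-benzofuran-2,7(3H,7aH)-dione (acetal on C8a, expected trans to the arm) | CC[C@H](C)/C=C(C)/C=C/C#CC1=C(Cl)C(=O)[C@@]2(C)OC(=O)C[C@H]2[C@@H]1C(OC)OC | intermediate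
27 | (3aS,4Z,7aS)-6-chloro-5-[(3E,5E,7S)-5,7-dimethylnona-3,5-dien-1-yn-1-yl]-4-(hydroxymethylidene)-7a-methyl-3a,4-dihydro-1-benzofuran-2,7(3H,7aH)-dione | CC[C@H](C)/C=C(C)/C=C/C#CC1=C(Cl)C(=O)[C@@]2(C)OC(=O)C[C@H]2/C1=C/O | intermediate (not isolated)
28 | (7S,8S)-5-chloro-3-[(1E,3E,5S)-3,5-dimethylhepta-1,3-dien-1-yl]-7-methyl-7,8-dihydro-6H-isochromen-6-one with cis-fused γ-lactone O(C7)–C(=O)–CH2–(C8) | CC[C@H](C)/C=C(C)/C=C/C1=CC2=C(Cl)C(=O)[C@@]3(C)OC(=O)C[C@H]3C2=CO1 | intermediate
29 | (4S)-4-methyloxetan-2-one | C[C@H]1CC(=O)O1 | starting material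
30 | 3′-[(3S)-3-hydroxybutanoyl] derivative of 28 (lithium enolate in the flask, C3′ not defined) | CC[C@H](C)/C=C(C)/C=C/C1=CC2=C(Cl)C(=O)[C@@]3(C)OC(=O)C(C(=O)C[C@H](C)O)[C@H]3C2=CO1 | intermediate (not isolated)
31 | (7S,8S)-5-chloro-3-[(1E,3E,5S)-3,5-dimethylhepta-1,3-dien-1-yl]-7-hydroxy-7-methyl-8-[(3R,6S)-6-methyl-2,4-dioxooxan-3-yl]-7,8-dihydro-6H-isochromen-6-one | CC[C@H](C)/C=C(C)/C=C/C1=CC2=C(Cl)C(=O)[C@@](C)(O)[C@@H]([C@@H]3C(=O)C[C@H](C)OC3=O)C2=CO1 | target

## Step count and least certain steps

Total step count: 16. Longest linear sequence: 14 steps (steps 1–10 and 13–16); the side chain (steps 11 and 12) joins in step 13.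

**Step 8 (key step, proposed new method).** The most likely failure is loss of HI from the tertiary α′-iodo ketone towards C8, followed by tautomerisation of the resulting dienone to a phenol, so that ring A is aromatised before the carboxylate closes. Oxidative dimerisation of the enolate, or iodination through the γ-enolate, are the other ways the dianion can be consumed. The fallback uses known chemistry and separates the two events. It sets out from 11, which is converted by LiN(iPr)2 and Me3SiCl into the bis(trimethylsilyl) derivative (silyl ester and C6–C7 silyl enol ether) F1. N-Bromosuccinimide brominates the silyl enol ether at C7 under neutral conditions, and work-up gives the tertiary α′-bromo acid F2 with bromine anti to the arm. AgOTf with 2,6-lutidine then removes bromide, and the carboxylate closes from the opposite face. The fallback comes back to the route at 13.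

**Step 16.** The lithium enolate has to be formed next to the electrophilic pyranone, so conjugate self-addition of the enolate to C1 or C3 of a second molecule can compete. The β-lactone may also be opened at its alkyl carbon, or the acyl transfer from the C7 oxygen may stall at the stage of 30. The fallback replaces the acyl donor by an aldehyde, which reacts at −78 °C within minutes. It sets out from 28, whose enolate is added to (3S)-3-[(tert-butyldimethylsilyl)oxy]butanal F3, a known compound made in two routine steps from the commercial (S)-hydroxy ester. This gives the aldol adduct F4, which is oxidised by the triacetoxy periodinane DMP to the silylated keto lactone F5. HF·pyridine removes the silyl group and gives neutral 30, where the fallback comes back to the route. Catalytic DBU then effects the translactonisation to 31 as a separate, observable step.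

**Step 14.** The dimethoxycarbenium ion may attack C5 of the silyl dienol ether or the electron-rich diene of the side chain, the lactone may be silylated as well, and the ynenone is exposed to a strong Lewis acid. The fallback changes to a base-free condensation. It sets out from 24, which is heated with tert-butoxybis(dimethylamino)methane in toluene; condensation at the only enolisable position, C8a, gives the dimethylaminomethylene dienone F6. Here the risk moves to conjugate addition of the liberated amine to the ynenone. Aqueous acid hydrolyses F6 to 27, where the fallback comes back to the route, and the gold-catalysed closure of step 15 follows.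

**Step 4.** Proton transfer may give the C8a enolate, which can expel the methylmalonate anion (retro-Michael fragmentation); re-addition would erode the configuration at C8. The fallback removes the leaving group before the ring is closed. It sets out from 6. Hydrogenolysis (H2, Pd(OH)2/C) followed by heating in toluene removes the three benzyl groups, decarboxylates the malonic acid and lactonises the hydroxy acid to (4S)-3-methyl-4-(2-oxopropyl)oxan-2-one F7. LiN(SiMe3)2 then closes ring A by attack of the methyl ketone enolate on the lactone carbonyl, which releases the hydroxyethyl arm and gives (5S)-5-(2-hydroxyethyl)-4-methylcyclohexane-1,3-dione F8. Acid-catalysed etherification with MeOH gives 10, where the fallback comes back to the route. The price is that C7 is now tertiary, so the regioisomeric enol ether must be separated and recycled by hydrolysis.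

## Further compounds

F1 | step 8 | trimethylsilyl 2-[(1R)-5-methoxy-2-methyl-3-[(trimethylsilyl)oxy]cyclohexa-2,4-dien-1-yl]acetate | COC1=CC(O[Si](C)(C)C)=C(C)[C@@H](CC(=O)O[Si](C)(C)C)C1
F2 | step 8 | 2-[(1R,2R)-2-bromo-5-methoxy-2-methyl-3-oxocyclohex-4-en-1-yl]acetic acid | COC1=CC(=O)[C@](C)(Br)[C@@H](CC(=O)O)C1
F3 | step 16 | (3S)-3-[(tert-butyldimethylsilyl)oxy]butanal | O=CC[C@H](C)O[Si](C)(C)C(C)(C)C
F4 | step 16 | 3′-[(3S)-3-[(tert-butyldimethylsilyl)oxy]-1-hydroxybutyl] derivative of 28 (mixture at C3′ and the carbinol carbon) | CC[C@H](C)/C=C(C)/C=C/C1=CC2=C(Cl)C(=O)[C@@]3(C)OC(=O)C(C(O)C[C@H](C)O[Si](C)(C)C(C)(C)C)[C@H]3C2=CO1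
F5 | step 16 | 3′-[(3S)-3-[(tert-butyldimethylsilyl)oxy]butanoyl] derivative of 28 (silyl ether of 30) | CC[C@H](C)/C=C(C)/C=C/C1=CC2=C(Cl)C(=O)[C@@]3(C)OC(=O)C(C(=O)C[C@H](C)O[Si](C)(C)C(C)(C)C)[C@H]3C2=CO1
F6 | step 14 | C8a-(dimethylaminomethylidene) derivative of 24 | CC[C@H](C)/C=C(C)/C=C/C#CC1=C(Cl)C(=O)[C@@]2(C)OC(=O)C[C@H]2C1=CN(C)C
F7 | step 4 | (4S)-3-methyl-4-(2-oxopropyl)oxan-2-one (C3 epimers) | CC(=O)C[C@@H]1CCOC(=O)C1C
F8 | step 4 | (5S)-5-(2-hydroxyethyl)-4-methylcyclohexane-1,3-dione (C4 epimers) | O=C1CC(=O)C(C)[C@@H](CCO)C1
A1 | alternative 1 | open-chain diynone with triethylsilyl ether at C7 and aldehyde-derived trimethylsilyl enol ether at C8a | CC[C@H](C)/C=C(C)/C=C/C#CC#CC(=O)[C@@](C)(O[Si](CC)(CC)CC)[C@@H](CCO[Si](C)(C)C(C)(C)C)C=CO[Si](C)(C)C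
A2 | alternative 1 | 3-dienynyl-4-formylcyclohex-2-enone with C7 triethylsilyl ether and C8 silyloxyethyl arm | CC[C@H](C)/C=C(C)/C=C/C#CC1=CC(=O)[C@@](C)(O[Si](CC)(CC)CC)[C@@H](CCO[Si](C)(C)C(C)(C)C)[C@@H]1C=O
A3 | alternative 2 | keto aldehyde with C4a dioxolane and enol-ether lactone on C8 | O=CCC1(OCCO1)C[C@H](C2=C(OC)C[C@H](C)OC2=O)C(C)=O
A4 | alternative 2 | ring A α-ketol with C4a dioxolane | O=C1CC2(OCCO2)C[C@H](C3=C(OC)C[C@H](C)OC3=O)[C@]1(C)O
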